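**Retrosynthetic overview**

1. The C40 chain is cut at C11=C12 (Wittig) into the ψ-side C25 aldehyde 29 (geranyl C10 + C5 + C10-dialdehyde, all by Wittig olefination) and the ring C15 phosphonium salt 18, which comes from enol triflate 13 and dienylstannane 15 by Stille coupling at C6–C7.
2. The only ring, the six-membered ring of the end group, is made in step 4 as cyclohexanone 9 by a one-pot [3+3] annulation that forms C1–C2 and C4–C5 together.
3. Enabling feature: the chain-bearing ring carbon C6 sits between C1 (CMe2) and C5 (C-methyl). At the ketone level C1 and C5 are the two α-carbons of 2-methylpentan-3-one (a 1,3-dinucleophile), and the other ring atoms C2–C3–C4 (CH2–CHO–CHO) are a glyceraldehyde-type 1,3-dielectrophile (iodide at C2, aldehyde at C4) that already holds the C3 stereocentre.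
4. C3 comes from methyl (R)-glycidate, C4 from chelation control in the aldol half of the annulation, and the C5=C6 double bond from enol triflation of the C6 ketone, which can only enolise towards C5 because C1 is quaternary.

Key step: step 4

Assumption: locants C1–C15 and primed locants follow carotenoid numbering. The methyl-bearing α-centre of 9–11 is drawn equatorial, but its configuration is irrelevant because it becomes sp2 in step 7. Z isomers at the newly formed disubstituted double bonds are the hindered type and are converged to E by the thermal equilibration given in the conditions. All polyenes are handled under argon in dim light.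

**Route**

Step 1
Reactants: 1 methyl (2R)-oxirane-2-carboxylate
Product: 2 methyl (2S)-2-hydroxy-3-iodopropanoate
Conditions: LiI, AcOH, THF, 0 °C → rt
Reagents that add atoms: lithium iodide, [Li+].[I-]
Why: Halohydrin formation by SN2 opening of the glycidic ester at the unsubstituted carbon; the stereocentre is untouched, and its descriptor changes from R to S only because CH2I outranks the ester carbon.

Step 2
Reactants: 2 methyl (2S)-2-hydroxy-3-iodopropanoate
Product: 3 methyl (2S)-2-(benzyloxy)-3-iodopropanoate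
Conditions: BnOC(=NH)CCl3, TfOH (cat.), CH2Cl2–cyclohexane, 0 °C → rt
Reagents that add atoms: benzyl 2,2,2-trichloroacetimidate, ClC(Cl)(Cl)C(=N)OCc1ccccc1
Why: Acid-catalysed O-benzylation with a trichloroacetimidate avoids the base that would close the iodohydrin to the epoxide or cause elimination.

Step 3
Reactants: 3 methyl (2S)-2-(benzyloxy)-3-iodopropanoate
Product: 4 (2S)-2-(benzyloxy)-3-iodopropanal
Conditions: (i-Bu)2AlH, CH2Cl2, −78 °C; MeOH, aq. potassium sodium tartrate; used crude at once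
Reagents that add atoms: none
Why: Partial reduction of an α-alkoxy ester with (i-Bu)2AlH should stop at the aldehyde because the chelated tetrahedral aluminium intermediate persists at −78 °C, and no base is present to epimerise or eliminate.

Step 4
Reactants: 4 (2S)-2-(benzyloxy)-3-iodopropanal; 5 2-methylpentan-3-one
Product: 9 (4R,5R,6R)-4-(benzyloxy)-5-hydroxy-2,2,6-trimethylcyclohexan-1-one, via lithium enolate 6 (not isolated), via bromomagnesium aldolate 7 (not isolated), via aldolate enolate 8 (not isolated)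
Conditions: 5, LiN(i-Pr)2 (1.05 equiv), THF, −78 °C; MgBr2·OEt2 (1.1 equiv); 4, −78 °C; then LiN(i-Pr)2 (1.3 equiv), DMPU, −78 → 0 °C; aq. NH4Cl
Reagents that add atoms: none
Why: Proposed new method: a one-pot [3+3] α,α'-annulation in which kinetic deprotonation of 5 at its CH2 gives enolate 6, whose magnesium-chelated aldol addition to the α-benzyloxy aldehyde 4 forms C4–C5, and a second equivalent of LiN(i-Pr)2 then enolises aldolate 7 at the only site away from the alkoxide, the isopropyl CH, so that enolate 8 closes the ring by C-alkylation on the primary iodide and forms C1–C2 together with the quaternary carbon. The closest known reaction types are chelation-controlled aldol additions of magnesium enolates to α-alkoxy aldehydes, the regioselective α'-enolisation and alkylation of ketone aldolate dianions, and base-mediated α,α'-annulations of ketones with 1,3-dielectrophiles; new is their union on a β-iodo aldehyde in one flask. The single ring closed is the cyclohexanone, by a 6-(enolendo)-exo-tet alkylation, the allowed mode for C-alkylation of an enolate whose C=C lies inside the forming six-membered ring. The carbinol centre C4 (C5 of 9) is set by attack on the five-membered chelate from the face opposite the CH2I group, which gives the 3,4-syn (ring-trans) relationship to the C3 centre carried over unchanged from 1; the methyl-bearing centre may epimerise and is erased in step 7. The step needs aldehyde addition before iodide displacement (secured by the rate difference at −78 °C), α' over α enolisation (secured by the adjacent alkoxide) and C- over O-alkylation (favoured by the lithium counter-ion, the iodide leaving group and the enolendo geometry).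

Step 5
Reactants: 9 (4R,5R,6R)-4-(benzyloxy)-5-hydroxy-2,2,6-trimethylcyclohexan-1-one
Product: 10 (4R,5R,6R)-4,5-dihydroxy-2,2,6-trimethylcyclohexan-1-one
Conditions: H2 (1 atm), palladium on carbon (Pd/C), EtOAc, rt
Reagents that add atoms: none
Why: Hydrogenolysis of the benzyl ether is done here because no alkene or C–I bond is present yet.

Step 6
Reactants: 10 (4R,5R,6R)-4,5-dihydroxy-2,2,6-trimethylcyclohexan-1-one
Product: 11 (4R,5R,6R)-4,5-bis[(tert-butyldimethylsilyl)oxy]-2,2,6-trimethylcyclohexan-1-one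
Conditions: TBSOTf (2.5 equiv), 2,6-lutidine, CH2Cl2, −40 → 0 °C
Reagents that add atoms: tert-butyldimethylsilyl trifluoromethanesulfonate, CC(C)(C)[Si](C)(C)OS(=O)(=O)C(F)(F)F
Why: Silylation of both secondary hydroxyls with a silyl triflate and a hindered pyridine base is mild enough to leave the β-oxy ketone intact (no retro-aldol).

Step 7
Reactants: 11 (4R,5R,6R)-4,5-bis[(tert-butyldimethylsilyl)oxy]-2,2,6-trimethylcyclohexan-1-one
Product: 13 (3R,4R)-3,4-bis[(tert-butyldimethylsilyl)oxy]-2,6,6-trimethylcyclohex-1-en-1-yl trifluoromethanesulfonate, via potassium enolate 12 (not isolated)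
Conditions: KN(SiMe3)2, THF, −78 °C; N-(5-chloropyridin-2-yl)bis(trifluoromethanesulfonimide), −78 → −20 °C
Reagents that add atoms: N-(5-chloropyridin-2-yl)-1,1,1-trifluoro-N-[(trifluoromethyl)sulfonyl]methanesulfonamide, FC(F)(F)S(=O)(=O)N(c1ccc(Cl)cn1)S(=O)(=O)C(F)(F)F
Why: Enol triflate formation is regiospecific because only the methyl-bearing α-carbon has a hydrogen, so the C5=C6 double bond is placed unambiguously and the temporary methine stereocentre disappears.

Step 8
Reactants: 14 (2E)-3-methylpent-2-en-4-yn-1-ol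
Product: 15 (2E,4E)-3-methyl-5-(tributylstannyl)penta-2,4-dien-1-ol
Conditions: Bu3SnH, PdCl2(PPh3)2 (2 mol %), THF, 0 °C
Reagents that add atoms: tributylstannane, CCCC[SnH](CCCC)CCCC
Why: Palladium-catalysed syn-hydrostannylation of the terminal alkyne should place tin at the terminal carbon and give the (E)-alkenylstannane; any internal regioisomer is removed by chromatography.

Step 9
Reactants: 13 (3R,4R)-3,4-bis[(tert-butyldimethylsilyl)oxy]-2,6,6-trimethylcyclohex-1-en-1-yl trifluoromethanesulfonate; 15 (2E,4E)-3-methyl-5-(tributylstannyl)penta-2,4-dien-1-ol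
Product: 16 (2E,4E)-5-{(3R,4R)-3,4-bis[(tert-butyldimethylsilyl)oxy]-2,6,6-trimethylcyclohex-1-en-1-yl}-3-methylpenta-2,4-dien-1-ol
Conditions: Pd2(dba)3 (2.5 mol %), AsPh3 (20 mol %), NMP, 50 °C
Reagents that add atoms: none
Why: Stille cross-coupling of a hindered cyclohexenyl triflate with an (E)-alkenylstannane forms C6–C7 with retention of alkene geometry, the weakly bound arsine ligand in a polar solvent speeding the transmetalation.

Step 10
Reactants: 16 (2E,4E)-5-{(3R,4R)-3,4-bis[(tert-butyldimethylsilyl)oxy]-2,6,6-trimethylcyclohex-1-en-1-yl}-3-methylpenta-2,4-dien-1-ol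
Product: 18 [(2E,4E)-5-{(3R,4R)-3,4-bis[(tert-butyldimethylsilyl)oxy]-2,6,6-trimethylcyclohex-1-en-1-yl}-3-methylpenta-2,4-dien-1-yl]triphenylphosphonium bromide, via allylic bromide 17 (not isolated)
Conditions: CBr4 (1.2 equiv), PPh3 (1.2 equiv), CH2Cl2, −20 °C; then PPh3 (1.5 equiv), rt
Reagents that add atoms: tetrabromomethane, BrC(Br)(Br)Br; triphenylphosphine, c1ccccc1P(c1ccccc1)c1ccccc1
Why: Appel bromination of the primary allylic alcohol under neutral conditions followed by SN2 quaternisation of PPh3 gives the Wittig salt without the acid that would ionise the allylic silyl ether.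

Step 11
Reactants: 19 (2E)-1-bromo-3,7-dimethylocta-2,6-diene (geranyl bromide)
Product: 20 [(2E)-3,7-dimethylocta-2,6-dien-1-yl]triphenylphosphonium bromide
Conditions: PPh3, toluene, rt
Reagents that add atoms: triphenylphosphine, c1ccccc1P(c1ccccc1)c1ccccc1
Why: SN2 quaternisation of PPh3 by a primary allylic bromide, with the E double bond retained.

Step 12
Reactants: 20 [(2E)-3,7-dimethylocta-2,6-dien-1-yl]triphenylphosphonium bromide; 21 ethyl (2E)-3-methyl-4-oxobut-2-enoate
Product: 23 ethyl (2E,4E,6E)-3,7,11-trimethyldodeca-2,4,6,10-tetraenoate, via geranyl ylide 22 (not isolated)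
Conditions: NaOEt, EtOH, 0 °C → rt; then n-heptane, reflux
Reagents that add atoms: none
Why: Wittig olefination of the aldehyde with the allylic ylide forms C7'=C8', and the hindered 4Z isomer should revert to 4E on heating while the two trisubstituted E double bonds come preformed from 20 and 21.

Step 13
Reactants: 23 ethyl (2E,4E,6E)-3,7,11-trimethyldodeca-2,4,6,10-tetraenoate
Product: 24 (2E,4E,6E)-3,7,11-trimethyldodeca-2,4,6,10-tetraen-1-ol
Conditions: (i-Bu)2AlH (2.2 equiv), toluene, −78 → 0 °C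
Reagents that add atoms: none
Why: 1,2-Reduction of the conjugated ester to the allylic alcohol with (i-Bu)2AlH leaves the polyene untouched.

Step 14
Reactants: 24 (2E,4E,6E)-3,7,11-trimethyldodeca-2,4,6,10-tetraen-1-ol
Product: 26 [(2E,4E,6E)-3,7,11-trimethyldodeca-2,4,6,10-tetraen-1-yl]triphenylphosphonium bromide, via C15 bromide 25 (not isolated)
Conditions: CBr4 (1.2 equiv), PPh3 (1.2 equiv), CH2Cl2, −20 °C; then PPh3 (1.5 equiv), rt
Reagents that add atoms: tetrabromomethane, BrC(Br)(Br)Br; triphenylphosphine, c1ccccc1P(c1ccccc1)c1ccccc1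
Why: Appel bromination and SN2 quaternisation as in step 10; the neutral SN2 path is chosen over an acid-mediated salt formation so that the 2E double bond is not scrambled through an allyl cation.

Step 15
Reactants: 26 [(2E,4E,6E)-3,7,11-trimethyldodeca-2,4,6,10-tetraen-1-yl]triphenylphosphonium bromide; 27 (2E,4E,6E)-2,7-dimethylocta-2,4,6-trienedial
Product: 29 (2E,4E,6E,8E,10E,12E,14E)-2,7,11,15,19-pentamethylicosa-2,4,6,8,10,12,14,18-octaenal, via C15 ylide 28 (not isolated)
Conditions: 27 (3 equiv), NaOMe, MeOH–CH2Cl2, 0 °C → rt; then n-heptane, reflux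
Reagents that add atoms: none
Why: Wittig mono-olefination of the symmetrical dialdehyde forms C11'=C12' and is held to one side by the excess of 27, which is recovered; heating converts the hindered Z isomer to E.

Step 16
Reactants: 18 [(2E,4E)-5-{(3R,4R)-3,4-bis[(tert-butyldimethylsilyl)oxy]-2,6,6-trimethylcyclohex-1-en-1-yl}-3-methylpenta-2,4-dien-1-yl]triphenylphosphonium bromide; 29 (2E,4E,6E,8E,10E,12E,14E)-2,7,11,15,19-pentamethylicosa-2,4,6,8,10,12,14,18-octaenal
Product: 31 (3R,4R)-3,4-bis[(tert-butyldimethylsilyl)oxy]-β,ψ-carotene (all-E), via ring ylide 30 (not isolated)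
Conditions: NaOMe, MeOH–CH2Cl2, 0 °C → rt; then n-heptane, reflux, argon, dark
Reagents that add atoms: none
Why: Wittig olefination forms C11=C12 and heating converts the hindered 11Z isomer to all-E; the silyloxy group at C4 is too poor a leaving group for vinylogous elimination from the ylide.

Step 17
Reactants: 31 (3R,4R)-3,4-bis[(tert-butyldimethylsilyl)oxy]-β,ψ-carotene
Product: 32 (3R,4R)-β,ψ-carotene-3,4-diol (all-E), the target
Conditions: Bu4NF, THF, 0 °C → rt
Reagents that add atoms: none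
Why: Fluoride-mediated cleavage of both silyl ethers under non-acidic conditions frees the diol without ionising the allylic C4 carbinol or touching a stereocentre.

**Compound list**

1 | methyl (2R)-oxirane-2-carboxylate | COC(=O)[C@H]1CO1 | starting material
2 | methyl (2S)-2-hydroxy-3-iodopropanoate | COC(=O)[C@H](O)CI | intermediate
3 | methyl (2S)-2-(benzyloxy)-3-iodopropanoate | COC(=O)[C@H](OCc1ccccc1)CI | intermediate
4 | (2S)-2-(benzyloxy)-3-iodopropanal | O=C[C@H](OCc1ccccc1)CI | intermediate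
5 | 2-methylpentan-3-one | CCC(=O)C(C)C | starting material
6 | lithium 2-methylpent-3-en-3-olate (E/Z mixture) | [Li+].CC=C([O-])C(C)C | intermediate (not isolated)
7 | bromomagnesium (2S,3R)-2-(benzyloxy)-1-iodo-4,6-dimethyl-5-oxoheptan-3-olate (epimers at C4) | CC(C)C(=O)C(C)[C@@H](O[Mg]Br)[C@H](OCc1ccccc1)CI | intermediate (not isolated)
8 | lithium bromomagnesium (5R,6S)-6-(benzyloxy)-7-iodo-2,4-dimethylhept-2-ene-3,5-bis(olate) | [Li+].CC(C)=C([O-])C(C)[C@@H](O[Mg]Br)[C@H](OCc1ccccc1)CI | intermediate (not isolated)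
9 | (4R,5R,6R)-4-(benzyloxy)-5-hydroxy-2,2,6-trimethylcyclohexan-1-one | O=C1[C@H](C)[C@@H](O)[C@H](OCc2ccccc2)CC1(C)C | intermediate
10 | (4R,5R,6R)-4,5-dihydroxy-2,2,6-trimethylcyclohexan-1-one | O=C1[C@H](C)[C@@H](O)[C@H](O)CC1(C)C | intermediate
11 | (4R,5R,6R)-4,5-bis[(tert-butyldimethylsilyl)oxy]-2,2,6-trimethylcyclohexan-1-one | O=C1[C@H](C)[C@@H](O[Si](C)(C)C(C)(C)C)[C@H](O[Si](C)(C)C(C)(C)C)CC1(C)C | intermediate
12 | potassium (3R,4R)-3,4-bis[(tert-butyldimethylsilyl)oxy]-2,6,6-trimethylcyclohex-1-en-1-olate | [K+].[O-]C1=C(C)[C@@H](O[Si](C)(C)C(C)(C)C)[C@H](O[Si](C)(C)C(C)(C)C)CC1(C)C | intermediate (not isolated)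
13 | (3R,4R)-3,4-bis[(tert-butyldimethylsilyl)oxy]-2,6,6-trimethylcyclohex-1-en-1-yl trifluoromethanesulfonate | FC(F)(F)S(=O)(=O)OC1=C(C)[C@@H](O[Si](C)(C)C(C)(C)C)[C@H](O[Si](C)(C)C(C)(C)C)CC1(C)C | intermediate
14 | (2E)-3-methylpent-2-en-4-yn-1-ol | OC/C=C(C)/C#C | starting material
15 | (2E,4E)-3-methyl-5-(tributylstannyl)penta-2,4-dien-1-ol | OC/C=C(C)/C=C/[Sn](CCCC)(CCCC)CCCC | intermediate
16 | (2E,4E)-5-{(3R,4R)-3,4-bis[(tert-butyldimethylsilyl)oxy]-2,6,6-trimethylcyclohex-1-en-1-yl}-3-methylpenta-2,4-dien-1-ol | OC/C=C(C)/C=C/C1=C(C)[C@@H](O[Si](C)(C)C(C)(C)C)[C@H](O[Si](C)(C)C(C)(C)C)CC1(C)C | intermediate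
17 | (3R,4R)-1-[(1E,3E)-5-bromo-3-methylpenta-1,3-dien-1-yl]-3,4-bis[(tert-butyldimethylsilyl)oxy]-2,6,6-trimethylcyclohex-1-ene | BrC/C=C(C)/C=C/C1=C(C)[C@@H](O[Si](C)(C)C(C)(C)C)[C@H](O[Si](C)(C)C(C)(C)C)CC1(C)C | intermediate (not isolated)
18 | [(2E,4E)-5-{(3R,4R)-3,4-bis[(tert-butyldimethylsilyl)oxy]-2,6,6-trimethylcyclohex-1-en-1-yl}-3-methylpenta-2,4-dien-1-yl]triphenylphosphonium bromide | [Br-].c1ccccc1[P+](c1ccccc1)(c1ccccc1)C/C=C(C)/C=C/C1=C(C)[C@@H](O[Si](C)(C)C(C)(C)C)[C@H](O[Si](C)(C)C(C)(C)C)CC1(C)C | intermediate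
19 | (2E)-1-bromo-3,7-dimethylocta-2,6-diene (geranyl bromide) | CC(C)=CCC/C(C)=C/CBr | starting material
20 | [(2E)-3,7-dimethylocta-2,6-dien-1-yl]triphenylphosphonium bromide | [Br-].CC(C)=CCC/C(C)=C/C[P+](c1ccccc1)(c1ccccc1)c1ccccc1 | intermediate
21 | ethyl (2E)-3-methyl-4-oxobut-2-enoate | CCOC(=O)/C=C(C)/C=O | starting material
22 | [(2E)-3,7-dimethylocta-2,6-dien-1-ylidene]triphenylphosphorane | CC(C)=CCC/C(C)=C/C=P(c1ccccc1)(c1ccccc1)c1ccccc1 | intermediate (not isolated)
23 | ethyl (2E,4E,6E)-3,7,11-trimethyldodeca-2,4,6,10-tetraenoate | CC(C)=CCC/C(C)=C/C=C/C(C)=C/C(=O)OCC | intermediate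
24 | (2E,4E,6E)-3,7,11-trimethyldodeca-2,4,6,10-tetraen-1-ol | CC(C)=CCC/C(C)=C/C=C/C(C)=C/CO | intermediate
25 | (2E,4E,6E)-1-bromo-3,7,11-trimethyldodeca-2,4,6,10-tetraene | CC(C)=CCC/C(C)=C/C=C/C(C)=C/CBr | intermediate (not isolated)
26 | [(2E,4E,6E)-3,7,11-trimethyldodeca-2,4,6,10-tetraen-1-yl]triphenylphosphonium bromide | [Br-].CC(C)=CCC/C(C)=C/C=C/C(C)=C/C[P+](c1ccccc1)(c1ccccc1)c1ccccc1 | intermediate
27 | (2E,4E,6E)-2,7-dimethylocta-2,4,6-trienedial | O=C/C(C)=C/C=C/C=C(C)/C=O | starting material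
28 | [(2E,4E,6E)-3,7,11-trimethyldodeca-2,4,6,10-tetraen-1-ylidene]triphenylphosphorane | CC(C)=CCC/C(C)=C/C=C/C(C)=C/C=P(c1ccccc1)(c1ccccc1)c1ccccc1 | intermediate (not isolated)
29 | (2E,4E,6E,8E,10E,12E,14E)-2,7,11,15,19-pentamethylicosa-2,4,6,8,10,12,14,18-octaenal (12'-apo-ψ-caroten-12'-al) | CC(C)=CCC/C(C)=C/C=C/C(C)=C/C=C/C(C)=C/C=C/C=C(C)/C=O | intermediate
30 | [(2E,4E)-5-{(3R,4R)-3,4-bis[(tert-butyldimethylsilyl)oxy]-2,6,6-trimethylcyclohex-1-en-1-yl}-3-methylpenta-2,4-dien-1-ylidene]triphenylphosphorane | c1ccccc1P(c1ccccc1)(c1ccccc1)=C/C=C(C)/C=C/C1=C(C)[C@@H](O[Si](C)(C)C(C)(C)C)[C@H](O[Si](C)(C)C(C)(C)C)CC1(C)C | intermediate (not isolated)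
31 | (3R,4R)-3,4-bis[(tert-butyldimethylsilyl)oxy]-β,ψ-carotene (all-E) | CC(C)=CCC/C(C)=C/C=C/C(C)=C/C=C/C(C)=C/C=C/C=C(C)/C=C/C=C(C)/C=C/C1=C(C)[C@@H](O[Si](C)(C)C(C)(C)C)[C@H](O[Si](C)(C)C(C)(C)C)CC1(C)C | intermediate
32 | (3R,4R)-β,ψ-carotene-3,4-diol (all-E) | CC(C)=CCC/C(C)=C/C=C/C(C)=C/C=C/C(C)=C/C=C/C=C(C)/C=C/C=C(C)/C=C/C1=C(C)[C@@H](O)[C@H](O)CC1(C)C | target

**Step count**

Total: 17 steps. Longest linear sequence: 11 steps (steps 1–7, 9, 10, 16, 17). Side branches: step 8 (stannane) and steps 11–15 (C25 aldehyde).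

**Steps most likely to fail, with fallbacks**

Step 4 (proposed new method). What may go wrong: incomplete facial control by the magnesium chelate in the aldol addition; retro-aldol or elimination of the aldolate during the second enolisation; and O-alkylation in place of C-alkylation in the ring closure. The fallback sets out from 4 and returns to the route at 9, with the two bonds formed in separate, known steps. Commercial 2-methylpent-1-en-3-one is converted with LiN(i-Pr)2 and Me3SiCl into 2-methyl-3-[(trimethylsilyl)oxy]penta-1,3-diene F1. A TiCl4-mediated, chelation-controlled Mukaiyama aldol addition of F1 to 4 (CH2Cl2, −78 °C) should give (5R,6S)-6-(benzyloxy)-5-hydroxy-7-iodo-2,4-dimethylhept-1-en-3-one F2. Silylation with Et3SiOTf and 2,6-lutidine gives (5R,6S)-6-(benzyloxy)-7-iodo-2,4-dimethyl-5-[(triethylsilyl)oxy]hept-1-en-3-one F3. Conjugate reduction of the isopropenyl ketone with LiBH(s-Bu)3 generates the tetrasubstituted enolate regiospecifically, and on warming with DMPU it cyclises (reductive alkylation of an enone) to (4R,5R,6R)-4-(benzyloxy)-2,2,6-trimethyl-5-[(triethylsilyl)oxy]cyclohexan-1-one F4. HF·pyridine in THF then gives 9.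

Step 9. What may go wrong: slow transmetalation at the triflate, which has substituents on both neighbouring ring carbons, so that protodestannylation and homocoupling of the stannane take over. The fallback sets out from 13 and returns at 16, building the side chain by olefination instead of cross-coupling. Formylation of 13 with CO (1 atm) and Bu3SnH under Pd(PPh3)4 catalysis, where CO insertion is little affected by hindrance, gives (3R,4R)-3,4-bis[(tert-butyldimethylsilyl)oxy]-2,6,6-trimethylcyclohex-1-ene-1-carbaldehyde F5. Horner–Wadsworth–Emmons olefination with triethyl 3-methyl-4-phosphonobut-2-enoate (n-BuLi, DMPU, THF) gives ethyl (2E,4E)-5-{(3R,4R)-3,4-bis[(tert-butyldimethylsilyl)oxy]-2,6,6-trimethylcyclohex-1-en-1-yl}-3-methylpenta-2,4-dienoate F6. Reduction with (i-Bu)2AlH gives 16.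

Step 10. What may go wrong: ionisation of the trienylic bromide, with allylic transposition or loss of the C4 silyloxy group (retro-type rearrangement) before the phosphine has reacted. The fallback sets out from 16 and 29 and returns at 31, with the roles of the final Wittig partners reversed so that no ring-side halide or ylide is needed. Oxidation of 16 with MnO2 gives (2E,4E)-5-{(3R,4R)-3,4-bis[(tert-butyldimethylsilyl)oxy]-2,6,6-trimethylcyclohex-1-en-1-yl}-3-methylpenta-2,4-dienal F7. Aldehyde 29 is reduced with NaBH4 to (2E,4E,6E,8E,10E,12E,14E)-2,7,11,15,19-pentamethylicosa-2,4,6,8,10,12,14,18-octaen-1-ol F8. PPh3·HBr in MeOH converts F8 into [(2E,4E,6E,8E,10E,12E,14E)-2,7,11,15,19-pentamethylicosa-2,4,6,8,10,12,14,18-octaen-1-yl]triphenylphosphonium bromide F9. Wittig olefination of F7 with F9 (NaOMe, MeOH–CH2Cl2, then heating in n-heptane) gives 31.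

**Further compounds**

F1 | step 4 | 2-methyl-3-[(trimethylsilyl)oxy]penta-1,3-diene | C=C(C)C(O[Si](C)(C)C)=CC
F2 | step 4 | (5R,6S)-6-(benzyloxy)-5-hydroxy-7-iodo-2,4-dimethylhept-1-en-3-one | C=C(C)C(=O)C(C)[C@@H](O)[C@H](OCc1ccccc1)CI
F3 | step 4 | (5R,6S)-6-(benzyloxy)-7-iodo-2,4-dimethyl-5-[(triethylsilyl)oxy]hept-1-en-3-one | C=C(C)C(=O)C(C)[C@@H](O[Si](CC)(CC)CC)[C@H](OCc1ccccc1)CI
F4 | step 4 | (4R,5R,6R)-4-(benzyloxy)-2,2,6-trimethyl-5-[(triethylsilyl)oxy]cyclohexan-1-one | O=C1[C@H](C)[C@@H](O[Si](CC)(CC)CC)[C@H](OCc2ccccc2)CC1(C)C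
F5 | step 9 | (3R,4R)-3,4-bis[(tert-butyldimethylsilyl)oxy]-2,6,6-trimethylcyclohex-1-ene-1-carbaldehyde | O=CC1=C(C)[C@@H](O[Si](C)(C)C(C)(C)C)[C@H](O[Si](C)(C)C(C)(C)C)CC1(C)C
F6 | step 9 | ethyl (2E,4E)-5-{(3R,4R)-3,4-bis[(tert-butyldimethylsilyl)oxy]-2,6,6-trimethylcyclohex-1-en-1-yl}-3-methylpenta-2,4-dienoate | CCOC(=O)/C=C(C)/C=C/C1=C(C)[C@@H](O[Si](C)(C)C(C)(C)C)[C@H](O[Si](C)(C)C(C)(C)C)CC1(C)C
F7 | step 10 | (2E,4E)-5-{(3R,4R)-3,4-bis[(tert-butyldimethylsilyl)oxy]-2,6,6-trimethylcyclohex-1-en-1-yl}-3-methylpenta-2,4-dienal | O=C/C=C(C)/C=C/C1=C(C)[C@@H](O[Si](C)(C)C(C)(C)C)[C@H](O[Si](C)(C)C(C)(C)C)CC1(C)C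
F8 | step 10 | (2E,4E,6E,8E,10E,12E,14E)-2,7,11,15,19-pentamethylicosa-2,4,6,8,10,12,14,18-octaen-1-ol | CC(C)=CCC/C(C)=C/C=C/C(C)=C/C=C/C(C)=C/C=C/C=C(C)/CO
F9 | step 10 | [(2E,4E,6E,8E,10E,12E,14E)-2,7,11,15,19-pentamethylicosa-2,4,6,8,10,12,14,18-octaen-1-yl]triphenylphosphonium bromide | [Br-].CC(C)=CCC/C(C)=C/C=C/C(C)=C/C=C/C(C)=C/C=C/C=C(C)/C[P+](c1ccccc1)(c1ccccc1)c1ccccc1
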